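## Retrosynthetic overview

- C6 methyl last: the target comes from a 6-methoxy-1,2-dioxane by methyl transfer to its cyclic peroxycarbenium ion; the C3 side chain directs the new quaternary centre (1,4-induction).
- 1,2-Dioxane: a C6 ketone takes up H2O2 and the perhydrate opens a cis-β-lactone at C3 with inversion, closing the peroxide ring and freeing the C1 acid.
- Key C6–C7 bond: the formyl C–H of a β-lactone aldehyde serves as an acyl anion equivalent and is alkylated by the homoallylic bromide of the side chain (nickel/photoredox/hydrogen-atom transfer), joining two normally electrophilic carbons.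
- Lactone aldehyde: catalytic asymmetric ketene–aldehyde cyclocondensation (sets C2 and C3), then ozonolysis. Bromide: butynyl Grignard plus 2,6,6-trimethylcyclohexenone, methylalumination/oxirane (E alkene), Appel bromination, oxidative transposition.
- Ring order: the carbocycle is bought in and its enone unveiled by transposition; the β-lactone is made second and consumed; the 1,2-dioxane is closed third.

Atom labels used below: C1 = ester carbon, C2 = its α-carbon, C3 and C6 = the oxygen-bearing dioxane carbons, C7–C12 = side chain toward the cyclohexenone. The target is (2S,3S,6R) with an E alkene.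

Assumption: O-trimethylsilylquinidine is taken as the cinchona catalyst that gives the (3S,4R) β-lactone of step 5; if its facial sense is the reverse, O-trimethylsilylquinine is used and nothing else changes.

## Route

Step 1
Reactants: 1 (4-bromobut-1-yn-1-yl)trimethylsilane; 2 2,6,6-trimethylcyclohex-2-en-1-one
Product: 5 rac-1-(but-3-yn-1-yl)-2,6,6-trimethylcyclohex-2-en-1-ol, via Grignard reagent 3 (not isolated), via silyl alkynol 4 (not isolated)
Conditions: Mg, THF, rt; 2, CeCl3, THF, −78 → 0 °C; then MeOH, K2CO3, rt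
Reagents that add atoms: none
Why: Grignard 1,2-addition to the hindered enone (CeCl3 suppresses conjugate addition) followed by protodesilylation of the alkynylsilane in the same pot; the carbinol centre is racemic and is erased in step 4.

Step 2
Reactants: 5 rac-1-(but-3-yn-1-yl)-2,6,6-trimethylcyclohex-2-en-1-ol; 6 oxirane
Product: 8 (3E)-6-(1-hydroxy-2,6,6-trimethylcyclohex-2-en-1-yl)-4-methylhex-3-en-1-ol (racemic), via alkenylalane 7 (not isolated)
Conditions: Me3Al (3.5 equiv), Cp2ZrCl2 (0.25 equiv), CH2Cl2, 0 °C → rt; n-BuLi, THF/hexane, −78 °C; 6, −78 → 0 °C; then H2O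
Reagents that add atoms: trimethylaluminium, C[Al](C)C
Why: Negishi zirconium-catalysed syn-methylalumination of the terminal alkyne (the hydroxyl is masked in situ as its aluminium alkoxide) and opening of oxirane by the alkenylalanate with retention at carbon, which fixes the E trisubstituted alkene.

Step 3
Reactants: 8 (3E)-6-(1-hydroxy-2,6,6-trimethylcyclohex-2-en-1-yl)-4-methylhex-3-en-1-ol
Product: 9 rac-1-[(3E)-6-bromo-3-methylhex-3-en-1-yl]-2,6,6-trimethylcyclohex-2-en-1-ol
Conditions: CBr4, PPh3, CH2Cl2, 0 °C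
Reagents that add atoms: tetrabromomethane, BrC(Br)(Br)Br
Why: Appel bromination is selective for the primary alcohol because the hindered tertiary allylic alcohol does not form an alkoxyphosphonium salt at 0 °C.

Step 4
Reactants: 9 rac-1-[(3E)-6-bromo-3-methylhex-3-en-1-yl]-2,6,6-trimethylcyclohex-2-en-1-ol
Product: 10 3-[(3E)-6-bromo-3-methylhex-3-en-1-yl]-2,4,4-trimethylcyclohex-2-en-1-one
Conditions: (C5H5NH)[CrO3Cl] (pyridinium chlorochromate), 4 Å MS, CH2Cl2, rt
Reagents that add atoms: pyridinium chlorochromate (C5H5NH)[CrO3Cl], c1cc[nH+]cc1.[O-][Cr](=O)(=O)Cl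
Why: Babler–Dauben oxidative 1,3-transposition, in which the tertiary allylic chromate ester undergoes a [3,3] shift and is oxidised to the 3-alkyl-2,4,4-trimethylcyclohexenone, removing the racemic carbinol centre while the bromide and the E alkene are untouched.

Step 5
Reactants: 11 pent-4-enal; 12 propanoyl chloride
Product: 14 (3S,4R)-4-(but-3-en-1-yl)-3-methyloxetan-2-one, via methylketene 13 (not isolated)
Conditions: O-trimethylsilylquinidine (10 mol%), LiClO4, iPr2NEt, CH2Cl2/Et2O, −78 °C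
Reagents that add atoms: none
Why: Cinchona alkaloid-catalysed acyl halide–aldehyde cyclocondensation (Wynberg-type ketene–aldehyde [2+2] through a chiral ammonium enolate) gives the cis-β-lactone with high dr and ee, setting C2 as S and C3 as R, the latter to be inverted in step 8.

Step 6
Reactants: 14 (3S,4R)-4-(but-3-en-1-yl)-3-methyloxetan-2-one
Product: 16 3-[(2R,3S)-3-methyl-4-oxooxetan-2-yl]propanal, via ozonide 15 (not isolated)
Conditions: O3, CH2Cl2, −78 °C; then PPh3, −78 °C → rt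
Reagents that add atoms: ozone, [O-][O+]=O
Why: Ozonolysis of the terminal alkene with reductive work-up gives the aldehyde under neutral conditions that leave the β-lactone and both stereocentres untouched.

Step 7
Reactants: 16 3-[(2R,3S)-3-methyl-4-oxooxetan-2-yl]propanal (1.5 equiv); 10 3-[(3E)-6-bromo-3-methylhex-3-en-1-yl]-2,4,4-trimethylcyclohex-2-en-1-one
Product: 17 (3S,4R)-3-methyl-4-[(6E)-7-methyl-3-oxo-9-(2,6,6-trimethyl-3-oxocyclohex-1-en-1-yl)non-6-en-1-yl]oxetan-2-one
Conditions: Ir[dF(CF3)ppy]2(dtbbpy)PF6 (1 mol%), NiBr2(dtbbpy) (10 mol%), quinuclidine (10 mol%), K2CO3, 1,4-dioxane, blue LEDs, rt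
Reagents that add atoms: none
Why: Nickel/photoredox/hydrogen-atom-transfer aldehyde C–H alkylation, in which the quinuclidinium radical cation abstracts the formyl hydrogen, nickel that has inserted into the C–Br bond of 10 captures the acyl radical and reductive elimination forms the C6–C7 ketone, so the aldehyde carbon acts as an acyl anion equivalent while the lactone, enone, alkene and both stereocentres are spectators.

Step 8
Reactants: 17 (3S,4R)-3-methyl-4-[(6E)-7-methyl-3-oxo-9-(2,6,6-trimethyl-3-oxocyclohex-1-en-1-yl)non-6-en-1-yl]oxetan-2-one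
Product: 19 (2S)-2-[(3S,6RS)-6-hydroxy-6-[(3E)-4-methyl-6-(2,6,6-trimethyl-3-oxocyclohex-1-en-1-yl)hex-3-en-1-yl]-1,2-dioxan-3-yl]propanoic acid, via ketone perhydrate 18 (not isolated)
Conditions: urea·H2O2 (3 equiv), Sc(OTf)3 (5 mol%), MeCN, 0 °C → rt
Reagents that add atoms: hydrogen peroxide (used as its urea adduct), OO
Why: Proposed new method: the C6 ketone adds H2O2 and the terminal OOH of the perhydrate attacks the lactone β-carbon in a 6-exo-tet SN2 alkyl–oxygen cleavage with carboxylate as leaving group, so C3 is inverted from R to S and the 1,2-dioxane closes as its C6 hemiketal without touching C2 or the alkenes; the closest known reactions are the neutral alkyl–oxygen hydrolysis of β-lactones with inversion and the ring closure of ketone perhydrates onto sp3 electrophiles.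

Step 9
Reactants: 19 (2S)-2-[(3S,6RS)-6-hydroxy-6-[(3E)-4-methyl-6-(2,6,6-trimethyl-3-oxocyclohex-1-en-1-yl)hex-3-en-1-yl]-1,2-dioxan-3-yl]propanoic acid
Product: 21 methyl (2S)-2-[(3S,6RS)-6-methoxy-6-[(3E)-4-methyl-6-(2,6,6-trimethyl-3-oxocyclohex-1-en-1-yl)hex-3-en-1-yl]-1,2-dioxan-3-yl]propanoate, via hemiketal methyl ester 20 (not isolated)
Conditions: TMSCHN2, MeOH/PhMe, 0 °C; then HC(OMe)3, CSA (5 mol%), MeOH, rt
Reagents that add atoms: (trimethylsilyl)diazomethane, C[Si](C)(C)C=[N+]=[N-]; trimethyl orthoformate, COC(OC)OC; methanol, CO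
Why: O-methylation of the acid by diazomethane generated in situ followed by acid-catalysed exchange of the peroxy hemiketal hydroxyl for methoxy (peroxyketal formation), neither of which touches C2 or C3, while the C6 mixture converges in step 10.

Step 10
Reactants: 21 methyl (2S)-2-[(3S,6RS)-6-methoxy-6-[(3E)-4-methyl-6-(2,6,6-trimethyl-3-oxocyclohex-1-en-1-yl)hex-3-en-1-yl]-1,2-dioxan-3-yl]propanoate
Product: 23 methyl (2S)-2-[(3S,6R)-6-methyl-6-[(3E)-4-methyl-6-(2,6,6-trimethyl-3-oxocyclohex-1-en-1-yl)hex-3-en-1-yl]-1,2-dioxan-3-yl]propanoate, via peroxycarbenium triflate 22 (not isolated)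
Conditions: Me3Al (4 equiv), TMSOTf (1.1 equiv), CH2Cl2, −78 → −40 °C
Reagents that add atoms: trimethylaluminium, C[Al](C)C
Why: Proposed new method: TMSOTf ionises the peroxyketal to the cyclic peroxycarbenium ion, which takes methyl from Me3Al along the axial trajectory of the half-chair that holds the C3 side chain pseudo-equatorial, so methyl ends cis to the side chain and C6 is R; the closest known reactions are Lewis acid-mediated substitutions of cyclic peroxyketals by allylsilanes and silyl ketene acetals through peroxycarbenium ions and the axial C-methylation of six-membered oxocarbenium ions by Me3Al.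

## Compound list

1 | (4-bromobut-1-yn-1-yl)trimethylsilane | C[Si](C)(C)C#CCCBr | starting material
2 | 2,6,6-trimethylcyclohex-2-en-1-one | CC1=CCCC(C)(C)C1=O | starting material
3 | [4-(trimethylsilyl)but-3-yn-1-yl]magnesium bromide | C[Si](C)(C)C#CCC[Mg]Br | intermediate
4 | rac-2,6,6-trimethyl-1-[4-(trimethylsilyl)but-3-yn-1-yl]cyclohex-2-en-1-ol | CC1=CCCC(C)(C)C1(O)CCC#C[Si](C)(C)C | intermediate
5 | rac-1-(but-3-yn-1-yl)-2,6,6-trimethylcyclohex-2-en-1-ol | CC1=CCCC(C)(C)C1(O)CCC#C | intermediate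
6 | oxirane | C1CO1 | starting material
7 | dimethylaluminium alkoxide of [(1E)-4-(1-hydroxy-2,6,6-trimethylcyclohex-2-en-1-yl)-2-methylbut-1-en-1-yl]dimethylalane | C[Al](C)/C=C(\C)CCC1(O[Al](C)C)C(C)=CCCC1(C)C | intermediate
8 | (3E)-6-(1-hydroxy-2,6,6-trimethylcyclohex-2-en-1-yl)-4-methylhex-3-en-1-ol (racemic) | OCC/C=C(\C)CCC1(O)C(C)=CCCC1(C)C | intermediate
9 | rac-1-[(3E)-6-bromo-3-methylhex-3-en-1-yl]-2,6,6-trimethylcyclohex-2-en-1-ol | BrCC/C=C(\C)CCC1(O)C(C)=CCCC1(C)C | intermediate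
10 | 3-[(3E)-6-bromo-3-methylhex-3-en-1-yl]-2,4,4-trimethylcyclohex-2-en-1-one | BrCC/C=C(\C)CCC1=C(C)C(=O)CCC1(C)C | intermediate
11 | pent-4-enal | C=CCCC=O | starting material
12 | propanoyl chloride | CCC(=O)Cl | starting material
13 | methylketene (prop-1-en-1-one) | CC=C=O | intermediate
14 | (3S,4R)-4-(but-3-en-1-yl)-3-methyloxetan-2-one | C[C@@H]1C(=O)O[C@@H]1CCC=C | intermediate
15 | (3S,4R)-3-methyl-4-[2-(1,2,4-trioxolan-3-yl)ethyl]oxetan-2-one | C[C@@H]1C(=O)O[C@@H]1CCC2OCOO2 | intermediate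
16 | 3-[(2R,3S)-3-methyl-4-oxooxetan-2-yl]propanal | C[C@@H]1C(=O)O[C@@H]1CCC=O | intermediate
17 | (3S,4R)-3-methyl-4-[(6E)-7-methyl-3-oxo-9-(2,6,6-trimethyl-3-oxocyclohex-1-en-1-yl)non-6-en-1-yl]oxetan-2-one | C[C@@H]1C(=O)O[C@@H]1CCC(=O)CC/C=C(\C)CCC2=C(C)C(=O)CCC2(C)C | intermediate
18 | (3S,4R)-4-[(6E)-3-hydroperoxy-3-hydroxy-7-methyl-9-(2,6,6-trimethyl-3-oxocyclohex-1-en-1-yl)non-6-en-1-yl]-3-methyloxetan-2-one | C[C@@H]1C(=O)O[C@@H]1CCC(O)(OO)CC/C=C(\C)CCC2=C(C)C(=O)CCC2(C)C | intermediate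
19 | (2S)-2-[(3S,6RS)-6-hydroxy-6-[(3E)-4-methyl-6-(2,6,6-trimethyl-3-oxocyclohex-1-en-1-yl)hex-3-en-1-yl]-1,2-dioxan-3-yl]propanoic acid | OC(=O)[C@@H](C)[C@@H]1CCC(O)(CC/C=C(\C)CCC2=C(C)C(=O)CCC2(C)C)OO1 | intermediate
20 | methyl (2S)-2-[(3S,6RS)-6-hydroxy-6-[(3E)-4-methyl-6-(2,6,6-trimethyl-3-oxocyclohex-1-en-1-yl)hex-3-en-1-yl]-1,2-dioxan-3-yl]propanoate | COC(=O)[C@@H](C)[C@@H]1CCC(O)(CC/C=C(\C)CCC2=C(C)C(=O)CCC2(C)C)OO1 | intermediate
21 | methyl (2S)-2-[(3S,6RS)-6-methoxy-6-[(3E)-4-methyl-6-(2,6,6-trimethyl-3-oxocyclohex-1-en-1-yl)hex-3-en-1-yl]-1,2-dioxan-3-yl]propanoate | COC(=O)[C@@H](C)[C@@H]1CCC(OC)(CC/C=C(\C)CCC2=C(C)C(=O)CCC2(C)C)OO1 | intermediate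
22 | cyclic peroxycarbenium triflate of 21 (C6=O+ within the dioxane ring) | COC(=O)[C@@H](C)[C@@H]1CCC(CC/C=C(\C)CCC2=C(C)C(=O)CCC2(C)C)=[O+]O1.[O-]S(=O)(=O)C(F)(F)F | intermediate
23 | methyl (2S)-2-[(3S,6R)-6-methyl-6-[(3E)-4-methyl-6-(2,6,6-trimethyl-3-oxocyclohex-1-en-1-yl)hex-3-en-1-yl]-1,2-dioxan-3-yl]propanoate | COC(=O)[C@@H](C)[C@@H]1CC[C@@](C)(CC/C=C(\C)CCC2=C(C)C(=O)CCC2(C)C)OO1 | target

## Step count and risks

Total step count: 10. Longest linear sequence: 8 (steps 1, 2, 3, 4, 7, 8, 9, 10).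

Steps most likely to fail:

Step 7 (fragment union). The β-lactone may be opened by quinuclidine or carbonate, and allylic hydrogen abstraction or slow capture of the primary bromide may lower the yield. The fallback sets out from 16 and comes back at 17. Aldehyde 16 is oxidised (NaClO2, NaH2PO4, 2-methylbut-2-ene) to 3-[(2R,3S)-3-methyl-4-oxooxetan-2-yl]propanoic acid F1. F1 is converted with 2,2'-dipyridyl disulfide and PPh3 into S-pyridin-2-yl 3-[(2R,3S)-3-methyl-4-oxooxetan-2-yl]propanethioate F2. F2 is joined to bromide 10 by a reductive cross-electrophile acylation (NiCl2(dme), dtbbpy, Zn, DMA), which gives 17 without amine or light.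

Step 8 (perhydrolysis and ring closure). H2O2 may attack the lactone carbonyl instead of the β-carbon, giving a peracid that can epoxidise the side chain, or the SN2 at the secondary carbon may be too slow. The fallback sets out from 17 and comes back at 20. Methanolysis of 17 (MeOH, catalytic K2CO3, 0 °C; acyl–oxygen cleavage, retention) gives methyl (2S,3R,9E)-3-hydroxy-2,10-dimethyl-6-oxo-12-(2,6,6-trimethyl-3-oxocyclohex-1-en-1-yl)dodec-9-enoate F3. Mesylation (MsCl, Et3N, 0 °C) gives methyl (2S,3R,9E)-3-(methanesulfonyloxy)-2,10-dimethyl-6-oxo-12-(2,6,6-trimethyl-3-oxocyclohex-1-en-1-yl)dodec-9-enoate F4. Treatment of F4 with urea·H2O2 and Sc(OTf)3 forms the C6 perhydrate, which displaces the mesylate intramolecularly with inversion and delivers 20; the ketalisation half of step 9 then gives 21.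

Step 10 (methyl transfer to the peroxycarbenium ion). Me3Al may cleave the O–O bond, the cation may lose a proton to an enol peroxide, or the wrong C6 epimer may dominate. The fallback sets out from 17 and comes back at 23, building C6 from an alkene instead. Methylenation of the saturated ketone (Zn, CH2Br2, TiCl4) gives (3S,4R)-3-methyl-4-[(6E)-7-methyl-3-methylidene-9-(2,6,6-trimethyl-3-oxocyclohex-1-en-1-yl)non-6-en-1-yl]oxetan-2-one F5. Perhydrolysis of the lactone with urea·H2O2 and Sc(OTf)3 (inversion at C3) gives (2S,3S,9E)-3-hydroperoxy-2,10-dimethyl-6-methylidene-12-(2,6,6-trimethyl-3-oxocyclohex-1-en-1-yl)dodec-9-enoic acid F6. TMSCHN2 gives its methyl ester, methyl (2S,3S,9E)-3-hydroperoxy-2,10-dimethyl-6-methylidene-12-(2,6,6-trimethyl-3-oxocyclohex-1-en-1-yl)dodec-9-enoate F7. Cycloperoxymercuration with Hg(OAc)2 (6-exo) gives methyl (2S)-2-[(3S,6RS)-6-[(acetoxymercurio)methyl]-6-[(3E)-4-methyl-6-(2,6,6-trimethyl-3-oxocyclohex-1-en-1-yl)hex-3-en-1-yl]-1,2-dioxan-3-yl]propanoate F8. Demercuration with NaBH4 gives 23 together with its C6 epimer, which is removed by HPLC.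

Further compounds
F1 | step 7 | 3-[(2R,3S)-3-methyl-4-oxooxetan-2-yl]propanoic acid | C[C@@H]1C(=O)O[C@@H]1CCC(O)=O
F2 | step 7 | S-pyridin-2-yl 3-[(2R,3S)-3-methyl-4-oxooxetan-2-yl]propanethioate | C[C@@H]1C(=O)O[C@@H]1CCC(=O)Sc1ccccn1
F3 | step 8 | methyl (2S,3R,9E)-3-hydroxy-2,10-dimethyl-6-oxo-12-(2,6,6-trimethyl-3-oxocyclohex-1-en-1-yl)dodec-9-enoate | COC(=O)[C@@H](C)[C@H](O)CCC(=O)CC/C=C(\C)CCC1=C(C)C(=O)CCC1(C)C
F4 | step 8 | methyl (2S,3R,9E)-3-(methanesulfonyloxy)-2,10-dimethyl-6-oxo-12-(2,6,6-trimethyl-3-oxocyclohex-1-en-1-yl)dodec-9-enoate | COC(=O)[C@@H](C)[C@H](OS(C)(=O)=O)CCC(=O)CC/C=C(\C)CCC1=C(C)C(=O)CCC1(C)C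
F5 | step 10 | (3S,4R)-3-methyl-4-[(6E)-7-methyl-3-methylidene-9-(2,6,6-trimethyl-3-oxocyclohex-1-en-1-yl)non-6-en-1-yl]oxetan-2-one | C[C@@H]1C(=O)O[C@@H]1CCC(=C)CC/C=C(\C)CCC2=C(C)C(=O)CCC2(C)C
F6 | step 10 | (2S,3S,9E)-3-hydroperoxy-2,10-dimethyl-6-methylidene-12-(2,6,6-trimethyl-3-oxocyclohex-1-en-1-yl)dodec-9-enoic acid | OC(=O)[C@@H](C)[C@@H](OO)CCC(=C)CC/C=C(\C)CCC1=C(C)C(=O)CCC1(C)C
F7 | step 10 | methyl (2S,3S,9E)-3-hydroperoxy-2,10-dimethyl-6-methylidene-12-(2,6,6-trimethyl-3-oxocyclohex-1-en-1-yl)dodec-9-enoate | COC(=O)[C@@H](C)[C@@H](OO)CCC(=C)CC/C=C(\C)CCC1=C(C)C(=O)CCC1(C)C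
F8 | step 10 | methyl (2S)-2-[(3S,6RS)-6-[(acetoxymercurio)methyl]-6-[(3E)-4-methyl-6-(2,6,6-trimethyl-3-oxocyclohex-1-en-1-yl)hex-3-en-1-yl]-1,2-dioxan-3-yl]propanoate | COC(=O)[C@@H](C)[C@@H]1CCC(C[Hg]OC(C)=O)(CC/C=C(\C)CCC2=C(C)C(=O)CCC2(C)C)OO1
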